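## The problem

Compound 24 is a trans-2,3-diarylindane whose benzo ring (ring B: B1 on Cb, B2 on the ketone carbon C1, oxygens on B3 and B5, B6 on Cc) also belongs to a dibenzo-fused cycloheptenone made up of C1, D1, D6, Ca, Cb, B1 and B2, where ring D is the outer resorcinol ring (D1 on C1, D6 on Ca, oxygens on D3 and D5). Ca carries a 4-hydroxyphenyl group, Cb is the ring-fusion CH, and Cd and Cc are the indane carbons bearing the 4-hydroxyphenyl and 3,5-dihydroxyphenyl groups; one diaryl ketone and eight free phenols complete the functionality. The four contiguous stereocentres Ca, Cb, Cd and Cc are all-trans, and each can be set from its neighbour: Cd against Cc by equilibration next to a carbonyl, Cb by the trans preference on the five-membered ring, Ca by attack anti to the Cb–Cd bond. Only the absolute configuration of the Cd/Cc pair therefore has to be brought in from outside. Ring B is substituted at five positions, and its acylated carbon B2 is no more reactive towards electrophiles than B4 or the ortho carbons of the Cc aryl, so B2 has to be marked early. The electron-rich rings are the fragile part: the phenols oxidise easily, the 4-oxygenated aryl on Cd can bridge to a cation at Cb or Cc, and the 3,5-dioxygenated aryl on Cc sits 1,3-cis to Ca and can trap a cation there, so the phenols are carried as methyl ethers to the last step and cationic chemistry is kept to one step. The feature that opens the chosen disconnection is that Cb is benzylic on B1, ortho to B2 which bears the C1 ketone, so its proton is acidic through a dienolate. Ca sits on D6, ortho to D1 on the other side of the same ketone, so an ester at D6 is held within reach of Cb.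

## Retrosynthesis

24 is the product of global O-demethylation of the octamethyl ether 23. Methyl ethers survive organolithium, amide-base and acid steps, and one BBr3 step removes all eight.

23 is cut at the Ca–aryl bond to the Ca carbinol 21 and anisole 22. The aryl must arrive as the nucleophile: it attacks the Ca cation on the face anti to Cd, which gives the natural configuration. The reverse order (aryl already on Ca, hydride last) would give the Ca epimer. 21 comes from ketone 20 by reduction of the alkyl aryl ketone beside the hindered diaryl ketone.

20 is cut at Ca–Cb to the benzophenone ester 17; this is the key disconnection. The neighbouring cuts are weaker. Cutting Ca–D6 needs a Ca cation next to an open-chain stereocentre, and cutting C1–B2 needs an acylation at B2 that ring B does not direct. Cutting Ca–Cb removes the seven-membered ring and the Cb stereocentre and leaves two aromatic pieces joined by one ketone. The forward step needs deprotonation at Cb only, C-acylation of a hindered benzoate, and thermodynamic control at Cb.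

17 is the methyl ester of keto acid 16, which is cut at C1–B2 to the aryl bromide 11 and the anhydride 14. The bromine fixes B2 without ambiguity, and the anhydride delivers C1 and Ca in one piece. The forward step needs the aryllithium 15 to attack the anhydride carbonyl meta to the methoxy groups.

14 is the anhydride of diacid 13, which comes from 1 by bromine–lithium exchange and carboxylation.

11 is the indanone 9 without its carbonyl oxygen, reached through the tosylhydrazone 10. The ketone is worth carrying to this point because it is what closes the five-membered ring and makes Cd epimerisable. It has to be removed without a cation at Cb, which the Cd aryl would divert.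

9 is one enantiomer of the racemic trans ketone 8, separated on a chiral phase. 8 is cut at Cc–B6 to the α-aryl chalcone 7 (Nazarov cyclisation). This cut uses the one nucleophilic position of ring B and sets the trans relation of Cd and Cc by equilibration. A cross-coupling α-arylation of a ketone enolate (Pd(OAc)2 with a phosphine) is excluded by the aryl bromide, and a catalytic asymmetric conjugate arylation would need an α-aryl enone, a poor acceptor class. Resolution is the price paid for a short, reliable entry.

7 is cut at the Cd=Cc alkene to deoxybenzoin 5 and aldehyde 6 (Knoevenagel). 5 is cut at Cb–Cd to the Weinreb amide 3 and the benzyl Grignard reagent 4. 3 comes from acid 1, which therefore supplies both ring D and ring B.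

## Roads not taken

Alternative 1: The cut is B1–B2: ring B is built last on a cyclopentanone that already holds Cb, Cd and Cc and carries a polycarbonyl side chain. Cs2CO3 would enolise the chain methylene between the aroyl carbonyl C1 and the B3 ketone, an aldol addition to the ring carbonyl B1 would close the six-membered ring, and loss of water with enolisation at B3 and B5 would give A1. A1 is the all-trans indane with a free resorcinol ring B, the ring D aroyl group at B2 and Ca as a silyl-protected carbinol that already bears its 4-methoxyphenyl group. Its merits are real. The B2 acyl group arrives with the ring, so no halogen marker and no regiochemical question arise. The seven-membered ring would later close by attack of ring D on a Ca cation stabilised by the 4-methoxyphenyl group; this is a safer way to install Ca than the chosen plan's intermolecular arylation of a less stabilised cation. Its weak points lie in the precursor: several enolisable positions and competing aldol and pyranone closures, an epimerisable Cb beside the ring ketone, and a cyclopentane stereotriad that must be assembled without help from an aromatic ring. The chosen plan sets against this commercial arenes, ring closures of well-known types and a shorter sequence.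

Alternative 2: The cut is Cc–Cd. A diazo group on the diaryl carbon that becomes Cc would be decomposed by dirhodium tetrakis[(S)-N-phthaloyl-adamantylglycinate], Rh2(S-PTAD)4, a chiral divalent rhodium dimer. The carbene would insert into a benzylic C–H bond of the 4-methoxybenzyl group on Cb and close the five-membered ring to A2, the methyl all-trans-indane-1-carboxylate. This creates Cd and Cc and their absolute configuration in one catalytic step. In that respect it is better than the chosen plan, which separates enantiomers and discards half of ketone 8. Its weakness is what remains after A2: ring D, C1 and the Ca aryl are all missing, and B2 is unmarked. The C1–B2 bond would have to be made by acylation in competition with B4 and the Cc aryl, and the ester carbon still has to become an arylated Ca inside a seven-membered ring. The electron-rich rings also offer the carbene other targets than the C–H bond. The chosen plan sets against the catalytic enantiocontrol a B2 position fixed from the first step and a single step that forms Ca–Cb and the last ring together.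

Alternative 3: The cut runs through ring D (D6–D1 and D3–D2). On heating, a 3-methoxyfuran attached to Ca would add across an ethynyl ketone on B2 in an intramolecular Diels–Alder reaction. This closes the seven-membered ring and forms ring D at once, and opening of the oxygen bridge gives A3, the heptamethyl ether of the target with a free hydroxyl at D3. It is the most convergent of the plans and needs no cation at Ca, since Ca and its aryl are in place before the ring closes; here it is better than the chosen plan. Its weak points are that the Ca stereocentre must be set in an open chain next to Cb and that 3-methoxyfurans are acid- and air-sensitive. The ynone must still be placed on the crowded B2 position. The cycloaddition has to form a seven-membered tether ring, which is slow and reversible for furans. The chosen plan sets against this simpler building blocks and a ring closure driven to completion by enolate formation.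

Key step: step 12

Remark on the chemistry: 4 is used as its commercial THF solution. The fallbacks to steps 13 and 14 assume that the natural arrangement at Ca and Cb is the most stable of the diastereomers differing at these two centres.

Step 1
Reactants: 1 2-bromo-3,5-dimethoxybenzoic acid
Product: 3 2-bromo-N,3,5-trimethoxy-N-methylbenzamide, via acid chloride 2 (not isolated)
Conditions: (COCl)2, DMF (cat.), CH2Cl2, 0 °C to rt; then MeNH(OMe)·HCl, Et3N, CH2Cl2, 0 °C
Reagents that add atoms: N,O-dimethylhydroxylamine hydrochloride, CNOC.Cl
Why: Acid chloride formation and aminolysis (nucleophilic acyl substitution); the Weinreb amide is chosen so that step 2 stops at the ketone.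

Step 2
Reactants: 3 2-bromo-N,3,5-trimethoxy-N-methylbenzamide; 4 (4-methoxybenzyl)magnesium chloride
Product: 5 1-(2-bromo-3,5-dimethoxyphenyl)-2-(4-methoxyphenyl)ethan-1-one
Conditions: THF, −20 to 0 °C; aq NH4Cl
Reagents that add atoms: none
Why: Weinreb ketone synthesis: the Grignard reagent adds once to a chelated tetrahedral intermediate that releases the ketone only on work-up; the aryl bromide does not exchange with a benzylmagnesium halide at this temperature.

Step 3
Reactants: 5 1-(2-bromo-3,5-dimethoxyphenyl)-2-(4-methoxyphenyl)ethan-1-one; 6 3,5-dimethoxybenzaldehyde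
Product: 7 1-(2-bromo-3,5-dimethoxyphenyl)-3-(3,5-dimethoxyphenyl)-2-(4-methoxyphenyl)prop-2-en-1-one (E/Z mixture)
Conditions: piperidine, AcOH, toluene, reflux, Dean–Stark
Reagents that add atoms: none
Why: Knoevenagel condensation of the doubly activated methylene of a deoxybenzoin with a non-enolisable aldehyde, driven by removal of water; the alkene geometry is irrelevant because both isomers converge in step 4.

Step 4
Reactants: 7 α-aryl chalcone (E/Z mixture)
Product: 8 (±)-trans-7-bromo-3-(3,5-dimethoxyphenyl)-4,6-dimethoxy-2-(4-methoxyphenyl)-2,3-dihydro-1H-inden-1-one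
Conditions: CF3CO2H, ClCH2CH2Cl, 70 °C
Reagents that add atoms: none
Why: Nazarov cyclisation of an aryl vinyl ketone: the hydroxypentadienyl cation is closed by B6, the only free ortho position of ring B and one activated by two methoxy groups, forming Cc–B6; the enol is protonated and C2 equilibrates in the acid, so the trans relation of Cd and Cc is set under thermodynamic control.

Step 5
Reactants: 8 (±)-trans-indanone
Product: 9 (2S,3S)-7-bromo-3-(3,5-dimethoxyphenyl)-4,6-dimethoxy-2-(4-methoxyphenyl)-2,3-dihydro-1H-inden-1-one
Conditions: preparative HPLC, amylose tris(3,5-dimethylphenylcarbamate) stationary phase, hexane/i-PrOH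
Reagents that add atoms: none
Why: Resolution of a racemate by chromatography on a chiral stationary phase, routine for rigid aryl ketones; the bromine atom allows the absolute configuration of the collected enantiomer to be assigned by anomalous-dispersion X-ray diffraction, and the separation is done early on inexpensive material.

Step 6
Reactants: 9 (2S,3S)-indanone
Product: 10 N'-[(2S,3S)-7-bromo-3-(3,5-dimethoxyphenyl)-4,6-dimethoxy-2-(4-methoxyphenyl)-2,3-dihydro-1H-inden-1-ylidene]-4-methylbenzenesulfonohydrazide
Conditions: TsNHNH2, TsOH·H2O (cat.), EtOH, 80 °C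
Reagents that add atoms: 4-methylbenzenesulfonohydrazide, Cc1ccc(cc1)S(=O)(=O)NN
Why: Hydrazone formation at the only carbonyl group; any epimerisation at C2 through the ene-hydrazine returns to the more stable trans isomer.

Step 7
Reactants: 10 tosylhydrazone
Product: 11 (1S,2S)-4-bromo-1-(3,5-dimethoxyphenyl)-5,7-dimethoxy-2-(4-methoxyphenyl)-2,3-dihydro-1H-indene
Conditions: catecholborane, CHCl3, 0 °C to rt; then NaOAc·3H2O, 60 °C
Reagents that add atoms: none
Why: Caglioti-type reductive deoxygenation of a tosylhydrazone: hydroboration of C=N, acetate-induced loss of sulfinate and loss of N2 from the diazene give the Cb methylene without a cation at Cb (which the Cd aryl would divert by bridging or elimination) and without touching the aryl bromide; Cd and Cc are not involved.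

Step 8
Reactants: 1 2-bromo-3,5-dimethoxybenzoic acid
Product: 13 3,5-dimethoxyphthalic acid, via dilithio benzoate 12 (not isolated)
Conditions: n-BuLi (2.2 equiv), THF, −78 °C; CO2 (g); then 2 M HCl
Reagents that add atoms: carbon dioxide, O=C=O
Why: Deprotonation of the acid, bromine–lithium exchange and carboxylation of the aryllithium, a standard route from 2-bromobenzoic acids to phthalic acids.

Step 9
Reactants: 13 3,5-dimethoxyphthalic acid
Product: 14 3,5-dimethoxyphthalic anhydride
Conditions: Ac2O, 120 °C
Reagents that add atoms: none
Why: Cyclodehydration of a 1,2-dicarboxylic acid to the five-membered anhydride.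

Step 10
Reactants: 11 (1S,2S)-4-bromoindane; 14 3,5-dimethoxyphthalic anhydride
Product: 16 2-{[(1S,2S)-1-(3,5-dimethoxyphenyl)-5,7-dimethoxy-2-(4-methoxyphenyl)-2,3-dihydro-1H-inden-4-yl]carbonyl}-4,6-dimethoxybenzoic acid, via aryllithium 15 (not isolated)
Conditions: t-BuLi (2.0 equiv), THF, −78 °C; cannulate into 14, THF, −78 to −20 °C; then 1 M HCl
Reagents that add atoms: none
Why: Bromine–lithium exchange and acylation of the aryllithium by a cyclic anhydride (2-aroylbenzoic acid synthesis); the carboxylate that forms prevents a second addition, and the hindered aryllithium should attack the carbonyl on D1, which is meta to both methoxy groups and unhindered, and not the D6 carbonyl, which is flanked by a methoxy group and deactivated by ortho and para donation.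

Step 11
Reactants: 16 keto acid
Product: 17 methyl 2-{[(1S,2S)-1-(3,5-dimethoxyphenyl)-5,7-dimethoxy-2-(4-methoxyphenyl)-2,3-dihydro-1H-inden-4-yl]carbonyl}-4,6-dimethoxybenzoate
Conditions: MeI, K2CO3, DMF, rt
Reagents that add atoms: iodomethane, CI
Why: SN2 alkylation of the carboxylate gives the open methyl ester and avoids the cyclic pseudo-ester that acid-catalysed esterification of 2-aroylbenzoic acids can give.

Step 12
Reactants: 17 benzophenone methyl ester
Product: 20 tetracyclic C1/Ca diketone heptamethyl ether (Ca trans to the Cd aryl), via potassium dienolate 18 (not isolated), via potassium enolate 19 (not isolated)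
Conditions: KN(SiMe3)2 (3 equiv), THF (0.01 M), −78 to 0 °C; AcOH; then DBU (20 mol %), CH2Cl2, rt
Reagents that add atoms: none
Why: KN(SiMe3)2 neither adds to nor reduces the non-enolisable diaryl ketone and removes the only proton conjugated with it, a benzylic Cb–H on B1 ortho to the acylated B2, giving the ortho-quinodimethane dienolate 18; potassium bridges the enolate oxygen and the B3 methoxy group, which turns ring D towards Cb. The Cb terminus of 18 adds to the D6 ester carbonyl held close by the benzophenone, and loss of methoxide closes the seven-membered ring in a 7-exo-trig acyl substitution (intramolecular Claisen, Dieckmann-type); the closest known reaction type is the cyclisation of laterally metalated ortho-alkyl aryl ketones and ortho-toluates onto esters. The new ketone makes the remaining Cb–H doubly activated, so the product is deprotonated to enolate 19, which makes the condensation irreversible and is why three equivalents of base are used. Site selectivity follows from conjugation: Cc–H and Cd–H are benzylic but cannot form a dienolate with the ketone, and O-acylation of 18 would give only a dearomatised enol lactone that reverts. The one new stereocentre, Cb, is set under thermodynamic control by Cd: protonation of 19 and brief equilibration with DBU through the same enolate place Ca trans to the 4-methoxyphenyl group on Cd, while Cd and Cc are never deprotonated. The step needs C-acylation of a 2,6-disubstituted benzoate, which rests on the rigid intramolecular geometry, and high dilution keeps intermolecular condensation down.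

Step 13
Reactants: 20 tetracyclic diketone
Product: 21 Ca carbinol of 20 (both Ca epimers)
Conditions: NaBH4, CeCl3·7H2O, MeOH/THF, −40 °C
Reagents that add atoms: none
Why: Luche-type borohydride reduction: the alkyl aryl ketone at Ca, activated by CeCl3, should react faster than the C1 diaryl ketone, which is conjugated with two rings and screened by B1 and the B3 methoxy group; the cerium salt keeps the medium non-basic so that Cb is neither enolised nor epimerised, and the configuration of the new carbinol is irrelevant because it is ionised in step 14.

Step 14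
Reactants: 21 Ca carbinol; 22 anisole
Product: 23 octamethyl ether of the target (Ca S; Cb R; Cd S; Cc S)
Conditions: CF3SO3H (10 mol %), anisole/CH2Cl2 (1:1), −40 to 0 °C
Reagents that add atoms: none
Why: Friedel–Crafts alkylation by a benzylic cation: ionisation gives a Ca cation stabilised by the ortho and para methoxy groups of ring D, and anisole, used as co-solvent to outrun internal nucleophiles, attacks through its para position on the face anti to the Cb–Cd bond, so the Ca configuration is set by Cb.

Step 15
Reactants: 23 octamethyl ether
Product: 24 target compound CNP0116600.1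
Conditions: BBr3 (16 equiv), CH2Cl2, −78 °C to rt; then MeOH, H2O
Reagents that add atoms: none
Why: Lewis-acid cleavage of aryl methyl ethers (boron complexation, bromide attack on methyl); no stereocentre carries a leaving group and the diaryl ketone is inert.

Compound list
1 | 2-bromo-3,5-dimethoxybenzoic acid | COc1cc(OC)c(Br)c(C(=O)O)c1 | starting material
2 | 2-bromo-3,5-dimethoxybenzoyl chloride | COc1cc(OC)c(Br)c(C(Cl)=O)c1 | intermediate (not isolated)
3 | 2-bromo-N,3,5-trimethoxy-N-methylbenzamide | COc1cc(OC)c(Br)c(C(=O)N(C)OC)c1 | intermediate
4 | (4-methoxybenzyl)magnesium chloride | COc1ccc(C[Mg]Cl)cc1 | starting material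
5 | 1-(2-bromo-3,5-dimethoxyphenyl)-2-(4-methoxyphenyl)ethan-1-one | COc1cc(OC)c(Br)c(C(=O)Cc2ccc(OC)cc2)c1 | intermediate
6 | 3,5-dimethoxybenzaldehyde | COc1cc(C=O)cc(OC)c1 | starting material
7 | 1-(2-bromo-3,5-dimethoxyphenyl)-3-(3,5-dimethoxyphenyl)-2-(4-methoxyphenyl)prop-2-en-1-one, E/Z mixture | COc1cc(OC)c(Br)c(C(=O)C(=Cc2cc(OC)cc(OC)c2)c2ccc(OC)cc2)c1 | intermediate
8 | (±)-trans-(2RS,3RS)-7-bromo-3-(3,5-dimethoxyphenyl)-4,6-dimethoxy-2-(4-methoxyphenyl)-2,3-dihydro-1H-inden-1-one, racemate (both enantiomers shown) | Brc1c(OC)cc(OC)c2c1C(=O)[C@H](c1ccc(OC)cc1)[C@H]2c1cc(OC)cc(OC)c1.Brc1c(OC)cc(OC)c2c1C(=O)[C@@H](c1ccc(OC)cc1)[C@@H]2c1cc(OC)cc(OC)c1 | intermediate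
9 | (2S,3S)-7-bromo-3-(3,5-dimethoxyphenyl)-4,6-dimethoxy-2-(4-methoxyphenyl)-2,3-dihydro-1H-inden-1-one | Brc1c(OC)cc(OC)c2c1C(=O)[C@H](c1ccc(OC)cc1)[C@H]2c1cc(OC)cc(OC)c1 | intermediate
10 | N'-[(2S,3S)-7-bromo-3-(3,5-dimethoxyphenyl)-4,6-dimethoxy-2-(4-methoxyphenyl)-2,3-dihydro-1H-inden-1-ylidene]-4-methylbenzenesulfonohydrazide | Brc1c(OC)cc(OC)c2c1C(=NNS(=O)(=O)c1ccc(C)cc1)[C@H](c1ccc(OC)cc1)[C@H]2c1cc(OC)cc(OC)c1 | intermediate
11 | (1S,2S)-4-bromo-1-(3,5-dimethoxyphenyl)-5,7-dimethoxy-2-(4-methoxyphenyl)-2,3-dihydro-1H-indene | Brc1c(OC)cc(OC)c2c1C[C@H](c1ccc(OC)cc1)[C@H]2c1cc(OC)cc(OC)c1 | intermediate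
12 | lithium 2-lithio-3,5-dimethoxybenzoate | COc1cc(OC)c([Li])c(C(=O)O[Li])c1 | intermediate (not isolated)
13 | 3,5-dimethoxyphthalic acid | COc1cc(OC)c(C(=O)O)c(C(=O)O)c1 | intermediate
14 | 3,5-dimethoxyphthalic anhydride (4,6-dimethoxy-2-benzofuran-1,3-dione) | COc1cc(OC)c2C(=O)OC(=O)c2c1 | intermediate
15 | [(1S,2S)-1-(3,5-dimethoxyphenyl)-5,7-dimethoxy-2-(4-methoxyphenyl)-2,3-dihydro-1H-inden-4-yl]lithium | [Li]c1c(OC)cc(OC)c2c1C[C@H](c1ccc(OC)cc1)[C@H]2c1cc(OC)cc(OC)c1 | intermediate (not isolated)
16 | 2-{[(1S,2S)-1-(3,5-dimethoxyphenyl)-5,7-dimethoxy-2-(4-methoxyphenyl)-2,3-dihydro-1H-inden-4-yl]carbonyl}-4,6-dimethoxybenzoic acid | O=C(c1cc(OC)cc(OC)c1C(=O)O)c1c(OC)cc(OC)c2c1C[C@H](c1ccc(OC)cc1)[C@H]2c1cc(OC)cc(OC)c1 | intermediate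
17 | methyl 2-{[(1S,2S)-1-(3,5-dimethoxyphenyl)-5,7-dimethoxy-2-(4-methoxyphenyl)-2,3-dihydro-1H-inden-4-yl]carbonyl}-4,6-dimethoxybenzoate | O=C(c1cc(OC)cc(OC)c1C(=O)OC)c1c(OC)cc(OC)c2c1C[C@H](c1ccc(OC)cc1)[C@H]2c1cc(OC)cc(OC)c1 | intermediate
18 | potassium dienolate of 17, deprotonated at Cb (ortho-quinodimethane enolate of the C1 ketone) | [K+].[O-]C(c1cc(OC)cc(OC)c1C(=O)OC)=C1C(OC)=CC(OC)=C2C1=C[C@H](c1ccc(OC)cc1)[C@H]2c1cc(OC)cc(OC)c1 | intermediate (not isolated)
19 | potassium enolate of 20 (Ca–O−, Ca=Cb) | O=C1c2cc(OC)cc(OC)c2C([O-])=C2c3c1c(OC)cc(OC)c3[C@H](c1cc(OC)cc(OC)c1)[C@H]2c1ccc(OC)cc1.[K+] | intermediate (not isolated)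
20 | tetracyclic diketone, heptamethyl ether: ketones at C1 and Ca, rings D and B each bearing two methoxy groups, indane Cb–Cd(4-methoxyphenyl)–Cc(3,5-dimethoxyphenyl); Ca trans to the Cd aryl, Cd and Cc aryls trans (Cb S, Cd R, Cc S) | O=C1c2cc(OC)cc(OC)c2C(=O)[C@@H]2c3c1c(OC)cc(OC)c3[C@H](c1cc(OC)cc(OC)c1)[C@H]2c1ccc(OC)cc1 | intermediate
21 | Ca carbinol of 20, both Ca epimers (Cb S, Cd R, Cc S) | O=C1c2cc(OC)cc(OC)c2C(O)[C@@H]2c3c1c(OC)cc(OC)c3[C@H](c1cc(OC)cc(OC)c1)[C@H]2c1ccc(OC)cc1 | intermediate
22 | anisole | COc1ccccc1 | starting material
23 | octamethyl ether of the target: 4-methoxyphenyl on Ca trans to Cd, all-trans (Ca S, Cb R, Cd S, Cc S) | O=C1c2cc(OC)cc(OC)c2[C@H](c2ccc(OC)cc2)[C@@H]2c3c1c(OC)cc(OC)c3[C@H](c1cc(OC)cc(OC)c1)[C@H]2c1ccc(OC)cc1 | intermediate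
24 | CNP0116600.1 (Ca S, Cb R, Cd S, Cc S) | O=C1c2cc(O)cc(O)c2[C@H](c2ccc(O)cc2)[C@@H]2c3c1c(O)cc(O)c3[C@H](c1cc(O)cc(O)c1)[C@H]2c1ccc(O)cc1 | target

Total step count: 15. Longest linear sequence: 13 steps (1 to 24 through steps 1–7 and 10–15); the anhydride branch (steps 8 and 9) joins at step 10.

Least certain steps

Step 12 (key step). The most likely failure is that acylation does not follow deprotonation. The C1 carbonyl is flanked by B1 and the B3 methoxy group and is twisted out of the plane of ring B, which weakens the dienolate. The ester is a 2,6-disubstituted, electron-rich benzoate, so proton return on quench would only give back 17; intermolecular condensation is the second risk. Fallback: make Ca a better electrophile and close the same bond by a dienolate aldol addition. Setting out from 17, LiAlH4 reduces ester and ketone to the diol F1. Swern oxidation ((COCl)2, DMSO, Et3N, −78 °C) converts both carbinols into the keto aldehyde F2; activated DMSO is chosen because it oxidises both hydroxyl groups before a lactol can form and be carried on to a phthalide. LiN(SiMe3)2 in THF at −78 °C with a cold quench (to avoid E1cB loss of water) closes the ring, with the aldehyde approaching Cb anti to the Cd aryl. This returns to the route at 21 and bypasses 20 and step 13.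

Step 14. Two processes threaten the arylation. The first is capture of the Ca cation by the 3,5-dimethoxyphenyl ring on Cc, which lies on the same face of the indane as Ca and is far more nucleophilic than anisole. The second is E1 loss of the Cb proton followed by reprotonation, which would scramble Cb. Fallback without a cation at Ca: setting out from 20, the enolate is trapped with PhNTf2 (KN(SiMe3)2, THF) as the enol triflate F3. Suzuki–Miyaura coupling with 4-methoxyphenylboronic acid (Pd(PPh3)4, K3PO4) gives the tetrasubstituted alkene F4. Hydrogenation over Pd/C from the face away from the Cd aryl gives the Cb epimer F5 of 23. KOt-Bu in t-BuOH/THF then equilibrates Cb through the ring B dienolate, which returns to the route at 23.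

Step 13. The likely failures are competing hydride addition to the C1 ketone and epimerisation at Cb before reduction, because the two carbonyls differ only moderately in reactivity. Fallback that differentiates the carbonyls by condensation instead of hydride addition: setting out from 20, TsNHNH2 should condense only with the alkyl aryl ketone to give the Ca tosylhydrazone F6. Heating F6 with 4-methoxyphenylboronic acid and K2CO3 in dioxane (reductive coupling of the derived diazo compound with the boronic acid, then protodeboronation) gives 23 together with its Ca epimer F7. KOt-Bu equilibration through the ring D dienolate converges on 23, where the route is rejoined; steps 13 and 14 are bypassed.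

Step 10. The risk is loss of regiocontrol in the anhydride opening (lithium chelation by the methoxy group could steer attack to the D6 carbonyl) and a second addition to the keto carboxylate. Fallback with unambiguous regiochemistry: setting out from 3 and 11, LiAlH4 at −78 °C reduces 3 to 2-bromo-3,5-dimethoxybenzaldehyde F8. Aryllithium 15, made from 11 as in step 10, adds to F8 to give the diaryl carbinol F9. MnO2 oxidises F9 to the bromo benzophenone F10. Methoxycarbonylation (Pd(OAc)2, Xantphos, CO, MeOH, Et3N, 90 °C) installs the ester, which returns to the route at 17.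

Further compounds
F1 | step 12 | diol from 17: [2-(hydroxymethyl)-3,5-dimethoxyphenyl][(1S,2S)-1-(3,5-dimethoxyphenyl)-5,7-dimethoxy-2-(4-methoxyphenyl)-2,3-dihydro-1H-inden-4-yl]methanol, both carbinol epimers | OCc1c(OC)cc(OC)cc1C(O)c1c(OC)cc(OC)c2c1C[C@H](c1ccc(OC)cc1)[C@H]2c1cc(OC)cc(OC)c1
F2 | step 12 | 2-{[(1S,2S)-1-(3,5-dimethoxyphenyl)-5,7-dimethoxy-2-(4-methoxyphenyl)-2,3-dihydro-1H-inden-4-yl]carbonyl}-4,6-dimethoxybenzaldehyde | O=Cc1c(OC)cc(OC)cc1C(=O)c1c(OC)cc(OC)c2c1C[C@H](c1ccc(OC)cc1)[C@H]2c1cc(OC)cc(OC)c1
F3 | step 14 | enol triflate of 20 (Ca–OSO2CF3, Ca=Cb) | O=C1c2cc(OC)cc(OC)c2C(OS(=O)(=O)C(F)(F)F)=C2c3c1c(OC)cc(OC)c3[C@H](c1cc(OC)cc(OC)c1)[C@H]2c1ccc(OC)cc1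
F4 | step 14 | Ca=Cb alkene bearing 4-methoxyphenyl on Ca | O=C1c2cc(OC)cc(OC)c2C(c2ccc(OC)cc2)=C2c3c1c(OC)cc(OC)c3[C@H](c1cc(OC)cc(OC)c1)[C@H]2c1ccc(OC)cc1
F5 | step 14 | Cb epimer of 23 (Ca S, Cb S, Cd S, Cc S) | O=C1c2cc(OC)cc(OC)c2[C@H](c2ccc(OC)cc2)[C@H]2c3c1c(OC)cc(OC)c3[C@H](c1cc(OC)cc(OC)c1)[C@H]2c1ccc(OC)cc1
F6 | step 13 | Ca tosylhydrazone of 20 | O=C1c2cc(OC)cc(OC)c2C(=NNS(=O)(=O)c2ccc(C)cc2)[C@@H]2c3c1c(OC)cc(OC)c3[C@H](c1cc(OC)cc(OC)c1)[C@H]2c1ccc(OC)cc1
F7 | step 13 | Ca epimer of 23 (Ca R, Cb R, Cd S, Cc S) | O=C1c2cc(OC)cc(OC)c2[C@@H](c2ccc(OC)cc2)[C@@H]2c3c1c(OC)cc(OC)c3[C@H](c1cc(OC)cc(OC)c1)[C@H]2c1ccc(OC)cc1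
F8 | step 10 | 2-bromo-3,5-dimethoxybenzaldehyde | COc1cc(OC)c(Br)c(C=O)c1
F9 | step 10 | (2-bromo-3,5-dimethoxyphenyl)[(1S,2S)-1-(3,5-dimethoxyphenyl)-5,7-dimethoxy-2-(4-methoxyphenyl)-2,3-dihydro-1H-inden-4-yl]methanol, both carbinol epimers | OC(c1cc(OC)cc(OC)c1Br)c1c(OC)cc(OC)c2c1C[C@H](c1ccc(OC)cc1)[C@H]2c1cc(OC)cc(OC)c1
F10 | step 10 | (2-bromo-3,5-dimethoxyphenyl)[(1S,2S)-1-(3,5-dimethoxyphenyl)-5,7-dimethoxy-2-(4-methoxyphenyl)-2,3-dihydro-1H-inden-4-yl]methanone | O=C(c1cc(OC)cc(OC)c1Br)c1c(OC)cc(OC)c2c1C[C@H](c1ccc(OC)cc1)[C@H]2c1cc(OC)cc(OC)c1
A1 | alternative 1 | all-trans indane with free resorcinol ring B, ring D aroyl group at B2 and Ca as tert-butyldimethylsilyl-protected (4-methoxyphenyl)carbinol | COc1ccc(cc1)[C@H](O[Si](C)(C)C(C)(C)C)[C@@H]2c3c(C(=O)c6cc(OC)cc(OC)c6)c(O)cc(O)c3[C@H](c4cc(OC)cc(OC)c4)[C@H]2c5ccc(OC)cc5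
A2 | alternative 2 | methyl all-trans-3-(3,5-dimethoxyphenyl)-4,6-dimethoxy-2-(4-methoxyphenyl)indane-1-carboxylate | COC(=O)[C@@H]1c2cc(OC)cc(OC)c2[C@H](c3cc(OC)cc(OC)c3)[C@H]1c4ccc(OC)cc4
A3 | alternative 3 | heptamethyl ether of the target with free hydroxyl at D3 of ring D | O=C1c2cc(O)cc(OC)c2[C@H](c2ccc(OC)cc2)[C@@H]2c3c1c(OC)cc(OC)c3[C@H](c1cc(OC)cc(OC)c1)[C@H]2c1ccc(OC)cc1
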